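## Retrosynthetic overview

- Target 12 ⇐ tetra-O-benzyl biflavanone 11 ⇐ diol 10, by two SNAr closures of ring C (O1–C8a and O1''–C8a'' bonds, fluoride as leaving group).
- 10 ⇐ 1,2-dioxane 9 (O–O reduction) ⇐ cyclobutane 8, by insertion of O2 into the bond between the two anisyl-bearing carbons.
- 8 ⇐ 7 ⇐ two molecules of chalcone 6, by enantioselective head-to-head [2+2] photodimerisation; 6 ⇐ ketone 3 + aldehyde 4; 3 ⇐ 5-fluororesorcinol 1.
- Feature used: the chain C2–C3–C3''–C2'' joining the two rings C is the carbon frame of a chalcone photodimer. Its extra C2–C2'' bond is later replaced by the ring oxygens O1 and O1''. The 5-OH/C4=O pair of ring A is the binding site for the chiral Lewis acid.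
- Ring order: cyclobutane (step 4), 1,2-dioxane (step 6), both rings C (step 8); rings A and B are bought.

Key step: step 4

Remark: flavanone numbering is used for the target, with double primes on the second unit; benzyl bromide, acetic acid and O2 are treated as reagents, not numbered compounds.

Remark (assumption): both antipodes of t-Bu-PyBox are commercial; the one that gives the (1S,2S,3R,4R)-cyclobutane 7 is to be fixed on the first run, and the route is written for it.

Remark: the precursor ketone is made from 5-fluororesorcinol because C-acylation para to a hydroxyl and selective 4-O-benzylation are better controlled than two successive SNAr reactions on a trifluoroarene.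

## Route

Step 1
Reactants: 1 5-fluorobenzene-1,3-diol
Product: 2 1-(2-fluoro-4,6-dihydroxyphenyl)ethan-1-one
Conditions: AcOH, ZnCl2, 140 °C
Reagents that add atoms: acetic acid, CC(=O)O
Why: Nencki-type Friedel–Crafts acylation of a resorcinol goes para to one hydroxyl and ortho to the other, as in the classical preparation of resacetophenone, so the acetyl group should enter the carbon flanked by OH and F and not the carbon between the two hydroxyls, any symmetric 2,6-dihydroxy isomer being removed by crystallisation.

Step 2
Reactants: 2 1-(2-fluoro-4,6-dihydroxyphenyl)ethan-1-one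
Product: 3 1-[4-(benzyloxy)-2-fluoro-6-hydroxyphenyl]ethan-1-one
Conditions: BnBr (1.05 equiv), K2CO3, acetone, reflux
Reagents that add atoms: benzyl bromide, BrCc1ccccc1
Why: Williamson etherification with one equivalent of benzyl bromide should take the free and more acidic 4-OH, because the 6-OH is held in a hydrogen bond to the ketone and is far less nucleophilic under carbonate conditions.

Step 3
Reactants: 3 1-[4-(benzyloxy)-2-fluoro-6-hydroxyphenyl]ethan-1-one; 4 4-methoxybenzaldehyde
Product: 6 (E)-1-[4-(benzyloxy)-2-fluoro-6-hydroxyphenyl]-3-(4-methoxyphenyl)prop-2-en-1-one, via aldol adduct 5 (not isolated)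
Conditions: KOH, EtOH, rt; then aq HCl
Reagents that add atoms: none
Why: Claisen–Schmidt condensation (aldol addition to the non-enolisable aldehyde, then E1cB loss of water) should give the conjugated E-enone as the thermodynamic product, the fluorinated ring being shielded from SNAr by its own phenoxide.

Step 4
Reactants: 6 (E)-1-[4-(benzyloxy)-2-fluoro-6-hydroxyphenyl]-3-(4-methoxyphenyl)prop-2-en-1-one (two molecules)
Product: 7 [(1S,2S,3R,4R)-3,4-bis(4-methoxyphenyl)cyclobutane-1,2-diyl]bis{[4-(benzyloxy)-2-fluoro-6-hydroxyphenyl]methanone} (all-trans; C2-symmetric)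
Conditions: Sc(OTf)3 (10 mol%), t-Bu-PyBox (15 mol%), Ru(bpy)3(PF6)2 (2.5 mol%), i-PrOAc–MeCN 3:1 (0.5 M), blue LEDs, rt, N2
Reagents that add atoms: none
Why: Proposed new method: the chalcone chelated through its phenol oxygen and carbonyl oxygen to the trivalent scandium–PyBox complex has a much lower triplet energy than free 6, so photoexcited Ru(bpy)3(PF6)2 passes triplet energy only to the bound molecule, whose twisted triplet bonds through its α-carbon to the α-carbon of a free chalcone and leaves a 1,4-diradical with two 4-methoxybenzylic ends (first bonding between the β-carbons would give the same head-to-head skeleton). After intersystem crossing the four-membered ring closes by radical–radical recombination between the two benzylic carbons. The closest known reactions are the chiral-Lewis-acid-catalysed triplet [2+2] cycloadditions of 2'-hydroxychalcones with dienes and styrenes and the racemic sensitised head-to-head photodimerisation of chalcones; the enantioselective homodimerisation has not been shown. The aroyl-bearing carbon of the bound chalcone is set by the tert-butyl group of the ligand, which screens one face of the chelated enone, and the aroyl-bearing carbon of the incoming chalcone takes the trans arrangement because the like diradical closes without strain whereas the unlike one is expected to revert to two chalcones. The two anisyl-bearing carbons close trans to their neighbours from the relaxed diradical, and their configuration is not critical because step 6 breaks the bond between them. The step needs head-to-head regiochemistry, secured by the doubly stabilised diradical, and excitation of the bound chalcone only, secured by the phenol–carbonyl chelate, with a high chalcone concentration so that dimerisation outruns E/Z decay.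

Step 5
Reactants: 7 [(1S,2S,3R,4R)-3,4-bis(4-methoxyphenyl)cyclobutane-1,2-diyl]bis{[4-(benzyloxy)-2-fluoro-6-hydroxyphenyl]methanone}
Product: 8 [(1S,2S,3R,4R)-3,4-bis(4-methoxyphenyl)cyclobutane-1,2-diyl]bis{[2,4-bis(benzyloxy)-6-fluorophenyl]methanone}
Conditions: BnBr (2.5 equiv), K2CO3, DMF, 50 °C
Reagents that add atoms: benzyl bromide, BrCc1ccccc1
Why: Williamson etherification of the two chelated phenols masks them so that the fluorinated rings stay electron-poor enough for the later SNAr, and since the all-trans cyclobutane is the thermodynamic isomer, reversible enolisation of the ketones under carbonate should not change it.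

Step 6
Reactants: 8 [(1S,2S,3R,4R)-3,4-bis(4-methoxyphenyl)cyclobutane-1,2-diyl]bis{[2,4-bis(benzyloxy)-6-fluorophenyl]methanone}
Product: 9 [(3R,4R,5R,6R)-3,6-bis(4-methoxyphenyl)-1,2-dioxane-4,5-diyl]bis{[2,4-bis(benzyloxy)-6-fluorophenyl]methanone} (all four substituents equatorial)
Conditions: 9,10-dicyanoanthracene (5 mol%), biphenyl (0.5 equiv), O2 (1 atm), MeCN–CH2Cl2, 420–440 nm LEDs, −20 °C
Reagents that add atoms: dioxygen, O=O
Why: photoinduced electron-transfer oxygenation of a 1,2-diarylcyclobutane, a known route to 3,6-diaryl-1,2-dioxanes, should remove one electron from the bis-anisyl unit, break the strained bond between the two anisyl carbons to a 1,4-radical cation and trap it with O2 or superoxide, the six-membered ring closing through a chair in which the two untouched trans aroyl groups and both anisyl groups are equatorial, which re-forms the two benzylic stereocentres with oxygen in the place of the broken C–C bond, while loss of a chalcone is disfavoured because it would have to leave as an electron-poor enone radical cation.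

Step 7
Reactants: 9 [(3R,4R,5R,6R)-3,6-bis(4-methoxyphenyl)-1,2-dioxane-4,5-diyl]bis{[2,4-bis(benzyloxy)-6-fluorophenyl]methanone}
Product: 10 (2R,3R)-1,4-bis[2,4-bis(benzyloxy)-6-fluorophenyl]-2,3-bis[(R)-hydroxy(4-methoxyphenyl)methyl]butane-1,4-dione
Conditions: Zn dust, AcOH–CH2Cl2, 0 °C to rt
Reagents that add atoms: none
Why: reductive cleavage of the peroxide O–O bond by zinc in acetic acid touches no C–O or C–C bond, so the 1,4-diol should keep all four stereocentres, and aryl fluorides, benzyl ethers and the hindered aryl ketones are inert to it.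

Step 8
Reactants: 10 (2R,3R)-1,4-bis[2,4-bis(benzyloxy)-6-fluorophenyl]-2,3-bis[(R)-hydroxy(4-methoxyphenyl)methyl]butane-1,4-dione
Product: 11 (2R,3R,2''R,3''R)-5,5'',7,7''-tetrakis(benzyloxy)-4',4'''-dimethoxy-3,3''-biflavanone (2,3-cis in both halves)
Conditions: KN(SiMe3)2 (2.05 equiv), THF, −78 °C; then DMF, −40 to 0 °C; AcOH quench
Reagents that add atoms: none
Why: double intramolecular SNAr (addition–elimination through a Meisenheimer complex stabilised by the ortho ketone) in which each benzylic alkoxide displaces the fluoride of the aroyl group on the adjacent carbon in a six-membered closure, the C2–O bond not being touched so that C2 keeps its configuration and the trans-diequatorial relation of the dioxane becomes 2,3-cis in ring C; the base is used in the exact amount and is consumed, which leaves nothing to epimerise the cis-flavanone at C3.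

Step 9
Reactants: 11 (2R,3R,2''R,3''R)-5,5'',7,7''-tetrakis(benzyloxy)-4',4'''-dimethoxy-3,3''-biflavanone
Product: 12 (2R,3R,2''R,3''R)-5,5'',7,7''-tetrahydroxy-4',4'''-dimethoxy-3,3''-biflavanone (target)
Conditions: H2 (1 atm), Pd/C, EtOAc–MeOH, rt
Reagents that add atoms: none
Why: hydrogenolysis of the four aryl benzyl ethers over palladium is far faster than cleavage of the cyclic benzylic C2–O1 bond or reduction of the chromanone carbonyl, and the neutral conditions leave the base-labile 2,3-cis relation untouched.

## Compound list

1 | 5-fluorobenzene-1,3-diol (5-fluororesorcinol) | Oc1cc(O)cc(F)c1 | starting material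
2 | 1-(2-fluoro-4,6-dihydroxyphenyl)ethan-1-one | CC(=O)c1c(O)cc(O)cc1F | intermediate
3 | 1-[4-(benzyloxy)-2-fluoro-6-hydroxyphenyl]ethan-1-one | CC(=O)c1c(O)cc(OCc2ccccc2)cc1F | intermediate
4 | 4-methoxybenzaldehyde | COc1ccc(C=O)cc1 | starting material
5 | 1-[4-(benzyloxy)-2-fluoro-6-hydroxyphenyl]-3-hydroxy-3-(4-methoxyphenyl)propan-1-one (aldol adduct, racemic, not isolated) | COc1ccc(C(O)CC(=O)c2c(O)cc(OCc3ccccc3)cc2F)cc1 | intermediate
6 | (E)-1-[4-(benzyloxy)-2-fluoro-6-hydroxyphenyl]-3-(4-methoxyphenyl)prop-2-en-1-one | COc1ccc(/C=C/C(=O)c2c(O)cc(OCc3ccccc3)cc2F)cc1 | intermediate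
7 | [(1S,2S,3R,4R)-3,4-bis(4-methoxyphenyl)cyclobutane-1,2-diyl]bis{[4-(benzyloxy)-2-fluoro-6-hydroxyphenyl]methanone} | COc1ccc(cc1)[C@H]1[C@H](C(=O)c2c(O)cc(OCc3ccccc3)cc2F)[C@@H](C(=O)c2c(O)cc(OCc3ccccc3)cc2F)[C@@H]1c1ccc(OC)cc1 | intermediate
8 | [(1S,2S,3R,4R)-3,4-bis(4-methoxyphenyl)cyclobutane-1,2-diyl]bis{[2,4-bis(benzyloxy)-6-fluorophenyl]methanone} | COc1ccc(cc1)[C@H]1[C@H](C(=O)c2c(OCc3ccccc3)cc(OCc3ccccc3)cc2F)[C@@H](C(=O)c2c(OCc3ccccc3)cc(OCc3ccccc3)cc2F)[C@@H]1c1ccc(OC)cc1 | intermediate
9 | [(3R,4R,5R,6R)-3,6-bis(4-methoxyphenyl)-1,2-dioxane-4,5-diyl]bis{[2,4-bis(benzyloxy)-6-fluorophenyl]methanone} | COc1ccc(cc1)[C@H]1[C@H](C(=O)c2c(OCc3ccccc3)cc(OCc3ccccc3)cc2F)[C@@H](C(=O)c2c(OCc3ccccc3)cc(OCc3ccccc3)cc2F)[C@H](c2ccc(OC)cc2)OO1 | intermediate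
10 | (2R,3R)-1,4-bis[2,4-bis(benzyloxy)-6-fluorophenyl]-2,3-bis[(R)-hydroxy(4-methoxyphenyl)methyl]butane-1,4-dione | COc1ccc(cc1)[C@H](O)[C@H](C(=O)c2c(OCc3ccccc3)cc(OCc3ccccc3)cc2F)[C@@H](C(=O)c2c(OCc3ccccc3)cc(OCc3ccccc3)cc2F)[C@@H](O)c1ccc(OC)cc1 | intermediate
11 | (2R,3R,2''R,3''R)-5,5'',7,7''-tetrakis(benzyloxy)-4',4'''-dimethoxy-3,3''-biflavanone | COc1ccc([C@@H]2Oc3cc(OCc4ccccc4)cc(OCc4ccccc4)c3C(=O)[C@@H]2[C@H]2C(=O)c3c(OCc4ccccc4)cc(OCc4ccccc4)cc3O[C@H]2c2ccc(OC)cc2)cc1 | intermediate
12 | (2R,3R,2''R,3''R)-5,5'',7,7''-tetrahydroxy-4',4'''-dimethoxy-3,3''-biflavanone | COc1ccc([C@@H]2Oc3cc(O)cc(O)c3C(=O)[C@@H]2[C@H]2C(=O)c3c(O)cc(O)cc3O[C@H]2c2ccc(OC)cc2)cc1 | target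

## Step count and risks

Total step count: 9. Longest linear sequence: 9 steps (1 to 12).

**Step 4 (proposed new method).**
- Risk: the bound triplet may decay by E/Z isomerisation faster than it adds to a second, electron-poor enone. It may also add with weak facial discrimination, or unbound chalcone may dimerise in a racemic background reaction.
- Fallback (known chemistry, resolution in place of asymmetric catalysis): it sets out from 6. O-Benzylation (BnBr, K2CO3, DMF) gives (E)-1-[2,4-bis(benzyloxy)-6-fluorophenyl]-3-(4-methoxyphenyl)prop-2-en-1-one F1. Triplet-sensitised head-to-head photodimerisation of F1 (Ir(ppy)3, blue LEDs, MeCN) should give the racemic all-trans dimer, that is 8 together with its mirror image, [(1R,2R,3S,4S)-3,4-bis(4-methoxyphenyl)cyclobutane-1,2-diyl]bis{[2,4-bis(benzyloxy)-6-fluorophenyl]methanone} F2. Preparative HPLC on a chiral stationary phase then delivers 8, where the route is rejoined; steps 4 and 5 are replaced.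

**Step 6.**
- Risk: the ring-opened radical cation may fragment into two chalcone units before oxygen is captured. The ring may also close with an anisyl group axial, or the dioxane may fragment further by electron transfer on over-irradiation.
- Fallback (dark hole-catalysed chain oxygenation in place of photosensitisation): it sets out from 8. A catalytic amount of the ground-state one-electron oxidant (2,4-Br2C6H3)3N·SbCl6 in O2-saturated CH2Cl2 at −78 °C should start a radical-cation chain in which the dioxane radical cation passes its hole to the next molecule of 8. No sensitiser radical anion or superoxide is present to return an electron to the ring-opened species, and at −78 °C the activated fragmentation is slowed more than the barrier-free capture of O2. The same chair closure leads back to 9; this fallback makes no new compound, F0.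

**Step 8.**
- Risk: the β-alkoxide may undergo retro-aldol loss of 4-methoxybenzaldehyde, or enolise at C3 (epimerisation or E1cB dehydration), before the aryl ether forms.
- Fallback (latent alkoxide released by catalytic fluoride in place of a stoichiometric base): it sets out from 10. Silylation (TMSCl, imidazole, CH2Cl2) gives (2R,3R)-1,4-bis[2,4-bis(benzyloxy)-6-fluorophenyl]-2,3-bis{(R)-(4-methoxyphenyl)[(trimethylsilyl)oxy]methyl}butane-1,4-dione F3. Treatment of F3 with Bu4N[Ph3SiF2] (10 mol%) in DMF at rt should start a silyl-ether SNAr in which the fluoride expelled by each ring closure frees the next alkoxide. The alkoxide concentration stays minimal and no base remains at the end; the route is rejoined at 11.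

## Further compounds

F1 | step 4 | (E)-1-[2,4-bis(benzyloxy)-6-fluorophenyl]-3-(4-methoxyphenyl)prop-2-en-1-one | COc1ccc(/C=C/C(=O)c2c(OCc3ccccc3)cc(OCc3ccccc3)cc2F)cc1
F2 | step 4 | [(1R,2R,3S,4S)-3,4-bis(4-methoxyphenyl)cyclobutane-1,2-diyl]bis{[2,4-bis(benzyloxy)-6-fluorophenyl]methanone} (mirror image of 8) | COc1ccc(cc1)[C@@H]1[C@@H](C(=O)c2c(OCc3ccccc3)cc(OCc3ccccc3)cc2F)[C@H](C(=O)c2c(OCc3ccccc3)cc(OCc3ccccc3)cc2F)[C@H]1c1ccc(OC)cc1
F0 | step 6 | none | none
F3 | step 8 | (2R,3R)-1,4-bis[2,4-bis(benzyloxy)-6-fluorophenyl]-2,3-bis{(R)-(4-methoxyphenyl)[(trimethylsilyl)oxy]methyl}butane-1,4-dione | COc1ccc(cc1)[C@H](O[Si](C)(C)C)[C@H](C(=O)c2c(OCc3ccccc3)cc(OCc3ccccc3)cc2F)[C@@H](C(=O)c2c(OCc3ccccc3)cc(OCc3ccccc3)cc2F)[C@@H](O[Si](C)(C)C)c1ccc(OC)cc1
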